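The route rests on one disconnection of the cyclopentane of the cyclopenta[c]pyran core: the C7 methyl group and the C7a–C1 bond lie trans on neighbouring ring carbons, with C4a beside them, which is the imprint of β-methylation and α-aldol reaction of a cyclopentenone whose carbonyl carbon becomes C4a. In a single operation the key step should form C7–CH3 and C7a–C1 and set C7, C7a and C1, the last as the anti aldol that an invertive lactonisation later corrects. Its precursors are cyclopent-2-en-1-one, dimethylzinc and 4-methoxy-5-methyl-2-oxo-2H-chromene-3-carbaldehyde; the surviving ketone then brings in C4, C3 and the acyl group of the pyran ring.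

Key step: step 4

Remarks on the chemistry:
- Atoms are numbered as in the cyclopenta[c]pyran of the target (C1, O2, C3, C4, C4a, C5, C6, C7, C7a).
- C4 of compounds 16–19 forms as a mixture of epimers and is drawn without configuration, because step 11 makes it sp2.
- Assumption: the (S,R,R) ligand is taken to deliver methyl to cyclopentenone with the facial sense it shows with six-membered enones; if the opposite sense is found, its enantiomer is used.
- Any minor aldol diastereomer formed in step 4 is removed by chromatography.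

Step 1
Reactants: 1 2'-hydroxy-6'-methylacetophenone; 2 diethyl carbonate
Product: 3 4-hydroxy-5-methyl-2H-chromen-2-one
Conditions: NaH (3 equiv), toluene, 110 °C; then 1 M HCl
Reagents that add atoms: none
Why: Claisen-type C-acylation of the ketone enolate by diethyl carbonate followed by lactonisation onto the phenoxide is the standard 4-hydroxycoumarin synthesis from 2-hydroxyacetophenones; no stereocentre is formed.

Step 2
Reactants: 3 4-hydroxy-5-methyl-2H-chromen-2-one
Product: 4 4-chloro-5-methyl-2-oxo-2H-chromene-3-carbaldehyde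
Conditions: POCl3 (3 equiv), DMF, 0 → 60 °C; then ice–water
Reagents that add atoms: N,N-dimethylformamide CN(C)C=O (formyl carbon); phosphoryl chloride O=P(Cl)(Cl)Cl (chlorine); water O (aldehyde oxygen)
Why: Vilsmeier–Haack formylation at the nucleophilic C3 of the 4-hydroxycoumarin, in which the chloroiminium reagent also turns the vinylogous acid hydroxyl into the 4-chloride, as is usual for this substrate class.

Step 3
Reactants: 4 4-chloro-5-methyl-2-oxo-2H-chromene-3-carbaldehyde
Product: 5 4-methoxy-5-methyl-2-oxo-2H-chromene-3-carbaldehyde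
Conditions: NaOMe (1.05 equiv), MeOH–THF, 0 °C
Reagents that add atoms: sodium methoxide [Na+].[O-]C
Why: Addition–elimination (vinylogous acyl substitution) of methoxide at C4, which is activated by both the formyl group and the lactone carbonyl, should replace chloride at low temperature with one equivalent of base.

Step 4
Reactants: 6 cyclopent-2-en-1-one; 7 dimethylzinc; 5 4-methoxy-5-methyl-2-oxo-2H-chromene-3-carbaldehyde
Product: 10 (2S,3S)-2-[(R)-hydroxy(4-methoxy-5-methyl-2-oxo-2H-chromen-3-yl)methyl]-3-methylcyclopentan-1-one, via zinc enolate 8 (not isolated), via zinc aldolate 9 (not isolated)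
Conditions: Cu(OTf)2 (3 mol%), (S,R,R)-phosphoramidite from (S)-BINOL and bis[(R)-1-phenylethyl]amine (6 mol%), 5 (1 equiv) and 6 (1.5 equiv) in toluene–CH2Cl2, 7 (1.8 equiv) added dropwise, −40 → −20 °C; then aq NH4Cl
Reagents that add atoms: none
Why: Me2Zn reduces Cu(OTf)2 to a monovalent methylcopper–phosphoramidite species that binds the enone, transfers methyl to the β-carbon through a π-complex and a trivalent copper intermediate, and leaves the oxygen on zinc as enolate 8. This is the known copper-catalysed asymmetric conjugate addition of dialkylzincs to cyclic enones run as a three-component coupling, in which the zinc enolate adds to the aldehyde in an aldol reaction; no ring is closed. C7 is fixed by the chiral ligand, which exposes one face of the enone to the methyl group. C7a is fixed by the new methyl group, because the aldehyde approaches the enolate on the opposite ring face and so gives the trans-2,3 pattern. C1 is fixed by a closed six-membered chair transition state on zinc, in which the ring-locked E enolate places the coumarinyl group equatorial and gives the anti aldol, by design the C1 epimer of the target. The step needs methyl transfer to the enone only; the unhindered enone should win over the aldehyde, whose C4 is tetrasubstituted and shielded by the peri 5-methyl group and whose carbonyl is inert to Me2Zn without a catalyst, while the aldehyde present from the start intercepts 8 before it adds to unreacted enone.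

Step 5
Reactants: 10 (2S,3S)-2-[(R)-hydroxy(4-methoxy-5-methyl-2-oxo-2H-chromen-3-yl)methyl]-3-methylcyclopentan-1-one
Product: 11 (2S,3S)-2-[(R)-(4-methoxy-5-methyl-2-oxo-2H-chromen-3-yl)(triethylsilyloxy)methyl]-3-methylcyclopentan-1-one
Conditions: TESOTf (1.3 equiv), 2,6-lutidine (2 equiv), CH2Cl2, −78 °C
Reagents that add atoms: triethylsilyl trifluoromethanesulfonate CC[Si](CC)(CC)OS(=O)(=O)C(F)(F)F
Why: A silyl triflate with a hindered pyridine base silylates the crowded secondary aldol hydroxyl at low temperature without retro-aldol cleavage or epimerisation, and the ether masks the alkoxide for the enolisation that follows.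

Step 6
Reactants: 11 (2S,3S)-2-[(R)-(4-methoxy-5-methyl-2-oxo-2H-chromen-3-yl)(triethylsilyloxy)methyl]-3-methylcyclopentan-1-one
Product: 13 (4S,5S)-5-[(R)-(4-methoxy-5-methyl-2-oxo-2H-chromen-3-yl)(triethylsilyloxy)methyl]-4-methylcyclopent-1-en-1-yl trifluoromethanesulfonate, via lithium enolate 12 (not isolated)
Conditions: LiN(i-Pr)2 (1.1 equiv, commercial solution), THF, −78 °C; then PhNTf2, −78 → 0 °C; aq NH4Cl
Reagents that add atoms: N-phenylbis(trifluoromethanesulfonimide) O=S(=O)(N(c1ccccc1)S(=O)(=O)C(F)(F)F)C(F)(F)F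
Why: Kinetic deprotonation by the bulky amide base takes a proton from the unhindered C5 methylene and not from the tertiary C7a–H flanked by two branches, and O-sulfonylation fixes the C4a=C5 enol triflate with the three stereocentres untouched.

Step 7
Reactants: 13 (4S,5S)-5-[(R)-(4-methoxy-5-methyl-2-oxo-2H-chromen-3-yl)(triethylsilyloxy)methyl]-4-methylcyclopent-1-en-1-yl trifluoromethanesulfonate; 14 benzyl 2-bromopropanoate (racemic)
Product: 16 benzyl 2-{(4S,5R)-5-[(R)-(4-methoxy-5-methyl-2-oxo-2H-chromen-3-yl)(triethylsilyloxy)methyl]-4-methylcyclopent-1-en-1-yl}propanoate (C4 epimers), via Reformatsky reagent 15 (not isolated)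
Conditions: 14 (2.5 equiv), Zn dust (TMSCl-activated), THF, 25 °C; then 13, Pd(PPh3)4 (5 mol%), THF, 50 °C
Reagents that add atoms: none
Why: Negishi-type cross-coupling of an enol triflate with a Reformatsky reagent (oxidative addition into C–OTf, transmetalation from zinc, reductive elimination) forms C4a–C4, and the benzyl ester is chosen so that the acid is later freed by hydrogen and not by hydroxide, which would attack the coumarin.

Step 8
Reactants: 16 benzyl 2-{(4S,5R)-5-[(R)-(4-methoxy-5-methyl-2-oxo-2H-chromen-3-yl)(triethylsilyloxy)methyl]-4-methylcyclopent-1-en-1-yl}propanoate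
Product: 17 2-{(1S,2R,3S)-2-[(R)-(4-methoxy-5-methyl-2-oxo-2H-chromen-3-yl)(triethylsilyloxy)methyl]-3-methylcyclopentyl}propanoic acid (C4 epimers)
Conditions: H2 (1 atm), 10% Pd/C, EtOAc, 20 °C
Reagents that add atoms: none
Why: Heterogeneous catalytic hydrogenation should deliver hydrogen to the C4a=C5 alkene from the ring face opposite the bulky silyloxy(coumarinyl)methyl group on the adjacent C7a, which places H-4a cis to H-7a and sets C4a as S, while the same catalyst hydrogenolyses the benzyl ester; the tetrasubstituted 4-methoxycoumarin double bond and the silyl ether should remain.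

Step 9
Reactants: 17 2-{(1S,2R,3S)-2-[(R)-(4-methoxy-5-methyl-2-oxo-2H-chromen-3-yl)(triethylsilyloxy)methyl]-3-methylcyclopentyl}propanoic acid
Product: 18 2-{(1S,2R,3S)-2-[(R)-hydroxy(4-methoxy-5-methyl-2-oxo-2H-chromen-3-yl)methyl]-3-methylcyclopentyl}propanoic acid (C4 epimers)
Conditions: HF·pyridine, pyridine, THF, 0 °C; crude product used at once
Reagents that add atoms: none
Why: Fluoride cleaves the triethylsilyl ether in a pyridine-buffered medium at 0 °C, where the δ-hydroxy acid should not close by itself with retention at C1.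

Step 10
Reactants: 18 2-{(1S,2R,3S)-2-[(R)-hydroxy(4-methoxy-5-methyl-2-oxo-2H-chromen-3-yl)methyl]-3-methylcyclopentyl}propanoic acid
Product: 19 (1S,4aS,7S,7aR)-1-(4-methoxy-5-methyl-2-oxo-2H-chromen-3-yl)-4,7-dimethylhexahydrocyclopenta[c]pyran-3(1H)-one (C4 epimers)
Conditions: PPh3 (3 equiv), DIAD (3 equiv), THF (0.005 M), 0 → 20 °C
Reagents that add atoms: none
Why: Mitsunobu lactonisation activates the C1 hydroxyl as an alkoxyphosphonium ion, which the tethered carboxylate displaces from the rear, so that C1 is inverted from R to S as the six-membered lactone closes between the cis-disposed arms on C4a and C7a; high dilution suppresses oligomers.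

Step 11
Reactants: 19 (1S,4aS,7S,7aR)-1-(4-methoxy-5-methyl-2-oxo-2H-chromen-3-yl)-4,7-dimethylhexahydrocyclopenta[c]pyran-3(1H)-one
Product: 21 (1S,4aS,7S,7aR)-1-(4-methoxy-5-methyl-2-oxo-2H-chromen-3-yl)-4,7-dimethyl-1,4a,5,6,7,7a-hexahydrocyclopenta[c]pyran-3-yl diphenyl phosphate, via potassium enolate 20 (not isolated)
Conditions: 19 and (PhO)2P(O)Cl (1.5 equiv), THF–DMPU, −78 °C; KN(SiMe3)2 (1.3 equiv) added dropwise
Reagents that add atoms: diphenyl chlorophosphate O=P(Cl)(Oc1ccccc1)Oc1ccccc1
Why: The lactone has a single α-hydrogen, at C4, so enolisation and O-phosphorylation (ketene acetal phosphate formation, known for six-membered lactones) should converge both C4 epimers on one C3=C4 enol derivative, the enolate being trapped as it forms.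

Step 12
Reactants: 21 (1S,4aS,7S,7aR)-1-(4-methoxy-5-methyl-2-oxo-2H-chromen-3-yl)-4,7-dimethyl-1,4a,5,6,7,7a-hexahydrocyclopenta[c]pyran-3-yl diphenyl phosphate
Product: 22 3-[(1S,4aS,7S,7aR)-4,7-dimethyl-3-(trimethylstannyl)-1,4a,5,6,7,7a-hexahydrocyclopenta[c]pyran-1-yl]-4-methoxy-5-methyl-2H-chromen-2-one
Conditions: (Me3Sn)2 (1.5 equiv), Pd(PPh3)4 (10 mol%), LiCl (3 equiv, additive), THF, 65 °C
Reagents that add atoms: hexamethylditin C[Sn](C)(C)[Sn](C)(C)C
Why: Palladium-catalysed stannylation of a lactone-derived ketene acetal phosphate with a distannane (oxidative addition into the C3–O bond, Sn–Sn transmetalation, reductive elimination) is established for this substrate class and turns C3 into a nucleophilic carbon.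

Step 13
Reactants: 22 3-[(1S,4aS,7S,7aR)-4,7-dimethyl-3-(trimethylstannyl)-1,4a,5,6,7,7a-hexahydrocyclopenta[c]pyran-1-yl]-4-methoxy-5-methyl-2H-chromen-2-one; 23 3-methylbutanoyl chloride
Product: 24 3-[(1S,4aS,7S,7aR)-4,7-dimethyl-3-(3-methylbutanoyl)-1,4a,5,6,7,7a-hexahydrocyclopenta[c]pyran-1-yl]-4-methoxy-5-methyl-2H-chromen-2-one
Conditions: 23 (1.5 equiv), PdCl2(PPh3)2 (5 mol%), toluene, 70 °C
Reagents that add atoms: none
Why: In this Stille ketone synthesis the acylpalladium chloride formed from the acid chloride takes the α-alkoxyalkenyl group from tin in preference to methyl, and reductive elimination forms the C3–acyl bond of the α-alkoxy enone without any organometallic that would attack the coumarin.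

Step 14
Reactants: 24 3-[(1S,4aS,7S,7aR)-4,7-dimethyl-3-(3-methylbutanoyl)-1,4a,5,6,7,7a-hexahydrocyclopenta[c]pyran-1-yl]-4-methoxy-5-methyl-2H-chromen-2-one
Product: 25 3-[(1S,4aS,7S,7aR)-4,7-dimethyl-3-(3-methylbutanoyl)-1,4a,5,6,7,7a-hexahydrocyclopenta[c]pyran-1-yl]-4-hydroxy-5-methyl-2H-chromen-2-one (CNP0124891.1)
Conditions: NaSEt (3 equiv), DMF, 20 → 40 °C; then 0.5 M HCl to pH 4, 0 °C
Reagents that add atoms: none
Why: The 4-methoxycoumarin is a vinylogous methyl ester whose oxyanion is a carboxylate-like leaving group, so thiolate should remove the methyl group by SN2 attack at carbon, C4 itself being shielded by the C3 substituent and the peri 5-methyl group; mild acidification then gives the neutral target with C1 untouched.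

Compound list
1 | 2'-hydroxy-6'-methylacetophenone | CC(=O)c1c(C)cccc1O | starting material
2 | diethyl carbonate | CCOC(=O)OCC | starting material
3 | 4-hydroxy-5-methyl-2H-chromen-2-one | Cc1cccc2oc(=O)cc(O)c12 | intermediate
4 | 4-chloro-5-methyl-2-oxo-2H-chromene-3-carbaldehyde | Cc1cccc2oc(=O)c(C=O)c(Cl)c12 | intermediate
5 | 4-methoxy-5-methyl-2-oxo-2H-chromene-3-carbaldehyde | O=Cc1c(OC)c2c(C)cccc2oc1=O | intermediate
6 | cyclopent-2-en-1-one | O=C1C=CCC1 | starting material
7 | dimethylzinc | C[Zn]C | starting material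
8 | methylzinc (S)-3-methylcyclopent-1-en-1-olate (zinc enolate) | C[Zn]OC1=C[C@@H](C)CC1 | intermediate (not isolated)
9 | methylzinc alkoxide of 10 (zinc aldolate) | O=C1CC[C@H](C)[C@H]1[C@@H](O[Zn]C)c1c(OC)c2c(C)cccc2oc1=O | intermediate (not isolated)
10 | (2S,3S)-2-[(R)-hydroxy(4-methoxy-5-methyl-2-oxo-2H-chromen-3-yl)methyl]-3-methylcyclopentan-1-one (trans-2,3, anti aldol) | O=C1CC[C@H](C)[C@H]1[C@@H](O)c1c(OC)c2c(C)cccc2oc1=O | intermediate
11 | (2S,3S)-2-[(R)-(4-methoxy-5-methyl-2-oxo-2H-chromen-3-yl)(triethylsilyloxy)methyl]-3-methylcyclopentan-1-one | O=C1CC[C@H](C)[C@H]1[C@@H](O[Si](CC)(CC)CC)c1c(OC)c2c(C)cccc2oc1=O | intermediate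
12 | lithium (4S,5S)-5-[(R)-(4-methoxy-5-methyl-2-oxo-2H-chromen-3-yl)(triethylsilyloxy)methyl]-4-methylcyclopent-1-en-1-olate | [Li]OC1=CC[C@H](C)[C@H]1[C@@H](O[Si](CC)(CC)CC)c1c(OC)c2c(C)cccc2oc1=O | intermediate (not isolated)
13 | (4S,5S)-5-[(R)-(4-methoxy-5-methyl-2-oxo-2H-chromen-3-yl)(triethylsilyloxy)methyl]-4-methylcyclopent-1-en-1-yl trifluoromethanesulfonate | O=S(=O)(OC1=CC[C@H](C)[C@H]1[C@@H](O[Si](CC)(CC)CC)c1c(OC)c2c(C)cccc2oc1=O)C(F)(F)F | intermediate
14 | benzyl 2-bromopropanoate (racemic) | CC(Br)C(=O)OCc1ccccc1 | starting material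
15 | [1-(benzyloxy)-1-oxopropan-2-yl]zinc bromide (Reformatsky reagent) | CC([Zn]Br)C(=O)OCc1ccccc1 | intermediate (not isolated)
16 | benzyl 2-{(4S,5R)-5-[(R)-(4-methoxy-5-methyl-2-oxo-2H-chromen-3-yl)(triethylsilyloxy)methyl]-4-methylcyclopent-1-en-1-yl}propanoate (C4 epimers) | CC(C(=O)OCc1ccccc1)C1=CC[C@H](C)[C@H]1[C@@H](O[Si](CC)(CC)CC)c1c(OC)c2c(C)cccc2oc1=O | intermediate
17 | 2-{(1S,2R,3S)-2-[(R)-(4-methoxy-5-methyl-2-oxo-2H-chromen-3-yl)(triethylsilyloxy)methyl]-3-methylcyclopentyl}propanoic acid (C4 epimers) | CC(C(=O)O)[C@H]1CC[C@H](C)[C@H]1[C@@H](O[Si](CC)(CC)CC)c1c(OC)c2c(C)cccc2oc1=O | intermediate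
18 | 2-{(1S,2R,3S)-2-[(R)-hydroxy(4-methoxy-5-methyl-2-oxo-2H-chromen-3-yl)methyl]-3-methylcyclopentyl}propanoic acid (C4 epimers) | CC(C(=O)O)[C@H]1CC[C@H](C)[C@H]1[C@@H](O)c1c(OC)c2c(C)cccc2oc1=O | intermediate
19 | (1S,4aS,7S,7aR)-1-(4-methoxy-5-methyl-2-oxo-2H-chromen-3-yl)-4,7-dimethylhexahydrocyclopenta[c]pyran-3(1H)-one (C4 epimers; H-1, H-4a and H-7a all cis) | CC1C(=O)O[C@H](c2c(OC)c3c(C)cccc3oc2=O)[C@H]2[C@@H]1CC[C@@H]2C | intermediate
20 | potassium enolate of 19 | CC1=C(O[K])O[C@H](c2c(OC)c3c(C)cccc3oc2=O)[C@H]2[C@@H]1CC[C@@H]2C | intermediate (not isolated)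
21 | (1S,4aS,7S,7aR)-1-(4-methoxy-5-methyl-2-oxo-2H-chromen-3-yl)-4,7-dimethyl-1,4a,5,6,7,7a-hexahydrocyclopenta[c]pyran-3-yl diphenyl phosphate | CC1=C(OP(=O)(Oc2ccccc2)Oc2ccccc2)O[C@H](c2c(OC)c3c(C)cccc3oc2=O)[C@H]2[C@@H]1CC[C@@H]2C | intermediate
22 | 3-[(1S,4aS,7S,7aR)-4,7-dimethyl-3-(trimethylstannyl)-1,4a,5,6,7,7a-hexahydrocyclopenta[c]pyran-1-yl]-4-methoxy-5-methyl-2H-chromen-2-one | CC1=C([Sn](C)(C)C)O[C@H](c2c(OC)c3c(C)cccc3oc2=O)[C@H]2[C@@H]1CC[C@@H]2C | intermediate
23 | 3-methylbutanoyl chloride | CC(C)CC(=O)Cl | starting material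
24 | 3-[(1S,4aS,7S,7aR)-4,7-dimethyl-3-(3-methylbutanoyl)-1,4a,5,6,7,7a-hexahydrocyclopenta[c]pyran-1-yl]-4-methoxy-5-methyl-2H-chromen-2-one | CC1=C(C(=O)CC(C)C)O[C@H](c2c(OC)c3c(C)cccc3oc2=O)[C@H]2[C@@H]1CC[C@@H]2C | intermediate
25 | 3-[(1S,4aS,7S,7aR)-4,7-dimethyl-3-(3-methylbutanoyl)-1,4a,5,6,7,7a-hexahydrocyclopenta[c]pyran-1-yl]-4-hydroxy-5-methyl-2H-chromen-2-one | CC1=C(C(=O)CC(C)C)O[C@H](c2c(O)c3c(C)cccc3oc2=O)[C@H]2[C@@H]1CC[C@@H]2C | target

Total step count: 14. Longest linear sequence: 14 steps (1 → 25); every step lies on this line.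

Steps most likely to fail

Step 4. Methyl may be transferred to the aldehyde (at the carbonyl or, by addition–elimination, at coumarin C4) in competition with the enone. Enolate 8 may add to unreacted enone. A loosely organised aldol may erode the anti preference, and the five-membered enone may give lower enantioselectivity than six-membered ones. The fallback separates the two bond formations and sets out from 6 and 7. The conjugate addition is run alone, with no aldehyde present and with whichever copper–ligand system serves the five-membered enone best. Zinc enolate 8 is silylated with TMSOTf to (S)-trimethyl[(3-methylcyclopent-1-en-1-yl)oxy]silane F1, which is purified. MeLi in THF at 0 °C then regenerates lithium (S)-3-methylcyclopent-1-en-1-olate F2, and ZnCl2 converts it into chlorozinc (S)-3-methylcyclopent-1-en-1-olate F3. Aldehyde 5 is added at −78 °C to give the chlorozinc aldolate F4, and aqueous NH4Cl returns the route to compound 10.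

Step 10. The substitution may run through acyl activation and so close with retention. The activated C1–O bond next to the electron-rich 4-methoxycoumarin may ionise with loss of configuration. The free hydroxy acid may also close with retention before it is activated. The fallback sets C1 by reduction and sets out from 18. Dess–Martin periodinane oxidises the carbinol to 2-{(1S,2R,3S)-2-[(4-methoxy-5-methyl-2-oxo-2H-chromen-3-yl)carbonyl]-3-methylcyclopentyl}propanoic acid F5. Asymmetric transfer hydrogenation with RuCl(p-cymene)(TsDPEN) and HCO2H–Et3N, using the catalyst enantiomer that delivers hydride to the face giving (S)-C1, should give the C1-epimeric hydroxy acid 2-{(1S,2R,3S)-2-[(S)-hydroxy(4-methoxy-5-methyl-2-oxo-2H-chromen-3-yl)methyl]-3-methylcyclopentyl}propanoic acid F6. Carbodiimide lactonisation (EDC·HCl, DMAP, CH2Cl2) closes F6 with retention and returns the route to compound 19.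

Step 12. Oxidative addition of zerovalent palladium into the hindered, tetrasubstituted ketene acetal phosphate may be slow. The phosphate may hydrolyse back to the lactone, and the stannane may suffer protodestannylation on isolation. The fallback avoids tin and sets out from 19. Enolate 20 is trapped with PhNTf2 as the ketene acetal triflate (1S,4aS,7S,7aR)-1-(4-methoxy-5-methyl-2-oxo-2H-chromen-3-yl)-4,7-dimethyl-1,4a,5,6,7,7a-hexahydrocyclopenta[c]pyran-3-yl trifluoromethanesulfonate F7. Nozaki–Hiyama–Kishi coupling with 3-methylbutanal (CrCl2, catalytic NiCl2, DMF) should give the allylic alcohol 3-[(1S,4aS,7S,7aR)-3-(1-hydroxy-3-methylbutyl)-4,7-dimethyl-1,4a,5,6,7,7a-hexahydrocyclopenta[c]pyran-1-yl]-4-methoxy-5-methyl-2H-chromen-2-one F8 as a mixture of carbinol epimers. Dess–Martin oxidation of F8 returns the route to compound 24.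

Further compounds
F1 | step 4 | (S)-trimethyl[(3-methylcyclopent-1-en-1-yl)oxy]silane | C[Si](C)(C)OC1=C[C@@H](C)CC1
F2 | step 4 | lithium (S)-3-methylcyclopent-1-en-1-olate | [Li]OC1=C[C@@H](C)CC1
F3 | step 4 | chlorozinc (S)-3-methylcyclopent-1-en-1-olate | Cl[Zn]OC1=C[C@@H](C)CC1
F4 | step 4 | chlorozinc alkoxide of 10 (chlorozinc aldolate) | O=C1CC[C@H](C)[C@H]1[C@@H](O[Zn]Cl)c1c(OC)c2c(C)cccc2oc1=O
F5 | step 10 | 2-{(1S,2R,3S)-2-[(4-methoxy-5-methyl-2-oxo-2H-chromen-3-yl)carbonyl]-3-methylcyclopentyl}propanoic acid | CC(C(=O)O)[C@H]1CC[C@H](C)[C@H]1C(=O)c1c(OC)c2c(C)cccc2oc1=O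
F6 | step 10 | 2-{(1S,2R,3S)-2-[(S)-hydroxy(4-methoxy-5-methyl-2-oxo-2H-chromen-3-yl)methyl]-3-methylcyclopentyl}propanoic acid | CC(C(=O)O)[C@H]1CC[C@H](C)[C@H]1[C@H](O)c1c(OC)c2c(C)cccc2oc1=O
F7 | step 12 | (1S,4aS,7S,7aR)-1-(4-methoxy-5-methyl-2-oxo-2H-chromen-3-yl)-4,7-dimethyl-1,4a,5,6,7,7a-hexahydrocyclopenta[c]pyran-3-yl trifluoromethanesulfonate | CC1=C(OS(=O)(=O)C(F)(F)F)O[C@H](c2c(OC)c3c(C)cccc3oc2=O)[C@H]2[C@@H]1CC[C@@H]2C
F8 | step 12 | 3-[(1S,4aS,7S,7aR)-3-(1-hydroxy-3-methylbutyl)-4,7-dimethyl-1,4a,5,6,7,7a-hexahydrocyclopenta[c]pyran-1-yl]-4-methoxy-5-methyl-2H-chromen-2-one | CC1=C(C(O)CC(C)C)O[C@H](c2c(OC)c3c(C)cccc3oc2=O)[C@H]2[C@@H]1CC[C@@H]2C
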